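The numbers of this flask stand for no real mixture; the flask was simulated.

The constants made me count lifetimes before anything else, so the flask stands here first.

substrate 0.25 M (fed, over 15 h); first nucleophile 0.250 M; second nucleophile 0.200 M; time 15 d
    substrate → intermediate (k1 = 0.35 /h)
    first nucleophile + intermediate → target (k2 = 10 /M/h)
    second nucleophile + intermediate → other capture product (k3 = 38 /M/h)
    intermediate → solvolysis product (k4 = 1.5 /h)
    crystals ⇌ target, rate k5*(cs5 - [target]) while solid is left; crystals form when [target] > cs5 (cs5 = 0.23 M, k5 = 1.7 /h)
    second nucleophile → decomposed reagent (k6 = 0.024 /h)
    second nucleophile + target ⇌ idle adduct, settled at all times (K7 = 5.8 /M)
- which holds at 15 d: what has brought the reaction to rest, or that it has not come to rest (it is still moving / all of the substrate has reacted / forward and back rates have come level / the first nucleophile has run out first)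
- share of the substrate used up at 15 d
- target at 15 d, in percent of the substrate charged
- other capture product at 15 d, in percent of the substrate charged
- amounts and yields of target count crystals and idle adduct too
- given per volume of solution although it is solid: crystals
- the reaction counts as stopped when no species that holds the substrate changes by six tenths of a point or more over the second half of the time
- run time (flask): 15 d

- The substrate's half-life is 1.98 h, and 174 such half-lives fit between the end of the feed and 15 d, so I took the substrate to be used up.
- The intermediate's half-life by solvolysis is 0.46 h, shorter than the feed, so I let it divide at each moment among three rates: each capture as a pseudo-first-order step, plus solvolysis.
- At the start, the second nucleophile took 65.5% and the first nucleophile 21.6%, but those shares belong to the start.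
- So I moved to the passage time, the middle of the feed plus one substrate lifetime: 10.4 h. By then 0.125 M of substrate had passed.
- Decay and capture at the start shares left 0.0741 M of second nucleophile and 0.223 M of first, which gave the second nucleophile 43.0%.
- The weak link was charging capture at the start share, which stood above this one. With the mean of the two, 54.3%, the second nucleophile stood at 0.0882 M.
- That gave the passage share, the part of the intermediate taken by the second nucleophile at the passage time: 47.3%. The target's share was 31.5%, which is 0.0788 M, less than the solubility, so I expected no crystals.
- The forecast said all of the substrate has reacted, with conversion 100%, target 32% and other capture product 45%, on the ground of “the second nucleophile winning early but fading through consumption, decay and adduct binding”. My other capture share stood 2.3 percentage points higher.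
- The flask gave all of the substrate has reacted, conversion 100%, target 31.6% and other capture product 45.7%. At 0.428 d the second nucleophile's capture ran at 1.5 times the first's, and my shares, 47.3% over 31.5%, had given 1.50. The target answer had moved by 5 points once the second nucleophile was charged at 0.146 M or at 0.266 M instead of 0.200 M; those are other flasks, and against the forecast for this flask it takes a different result at the charges given.
- For the neighbour flask with 0.80 M of second nucleophile, the start share 88.4% left 0.513 M at the passage time, and with the first nucleophile taken at its charge the passage share came to 83.0%. That neighbour flask gave 83.1% of other capture product.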